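**Plan**

- Retrosynthetic cuts, in order: the enyne C(sp)–C(sp2) bond (Sonogashira); the carboxyl group (from a primary alcohol); O2–C3 of the 1,2-dioxane (SN2 by a C6 hydroperoxy ketal) and the C6 peroxyketal (ozonolysis of a 1,1-disubstituted alkene in MeOH); the C6–side-chain bond (alkyllithium + γ-lactone); the lactone O–C3 bond (Baeyer–Villiger of a cyclobutanone); and C3–C4 (ring expansion of a cyclopropanol).
- Enabling feature: in the ring O1–O2–C3–C4–C5–C6 the peroxide-bearing methine C3 and the ketal carbon C6 are 1,4-related through the C4–C5 ethano bridge. The four carbons are therefore a cyclobutanone in disguise (C6 = C=O, C3 = α-carbon), and its C4–C5 unit can come from the CH2–CH2 of a cyclopropanol.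
- Forward order: cyclopropane (Kulinkovich) → cyclobutanone by closure of C3–C4 → γ-lactone after cleavage of the temporary C3–C6 bond → side chain added at C6, acyclic mesylate → 1,2-dioxane → enyne coupling → acid.
- Stereochemistry: C3 comes from (S)-α-hydroxy-γ-butyrolactone, relayed by inversion (ring expansion), retention (Baeyer–Villiger) and inversion (peroxide SN2). C6 is set by anomeric equilibration of the methoxy peroxyketal. The E alkene comes from syn hydrozirconation.

Key step: step 3

Remark: C6 is a ketal-type centre that equilibrates through the cyclic peroxycarbenium ion in acidic methanol, so it is placed under thermodynamic (anomeric) control and only C3 needs absolute control; 1, 7 and 16 are taken as commercial.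

Step 1
Reactants: 1 (3S)-3-hydroxyoxolan-2-one [(S)-α-hydroxy-γ-butyrolactone]
Product: 2 1-[(1S)-1,3-dihydroxypropyl]cyclopropan-1-ol
Conditions: EtMgBr (4 equiv), Ti(OiPr)4 (0.3 equiv), THF, 0 °C to rt; then H2O
Reagents that add atoms: ethylmagnesium bromide, CC[Mg]Br
Why: Kulinkovich cyclopropanation, in which the first equivalent of Grignard reagent converts the hydroxyl into its magnesium alkoxide and the titanacyclopropane formed from EtMgBr and Ti(OiPr)4 then adds twice to the lactone carbonyl as a 1,2-dicarbanion to give the cyclopropanol and release the primary alkoxide, the alkoxide-bearing C3 stereocentre being carried over unchanged.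

Step 2
Reactants: 2 1-[(1S)-1,3-dihydroxypropyl]cyclopropan-1-ol
Product: 3 1-[(1S)-3-[tert-butyl(dimethyl)silyl]oxy-1-hydroxypropyl]cyclopropan-1-ol
Conditions: TBSCl (1.05 equiv), imidazole, CH2Cl2/DMF, −20 to 0 °C
Reagents that add atoms: tert-butyldimethylsilyl chloride, CC(C)(C)[Si](C)(C)Cl
Why: Silyl ether formation under steric control, in which the unhindered primary hydroxyl should react well before the secondary carbinol next to the quaternary cyclopropane carbon and before the tertiary cyclopropanol, with no stereocentre touched.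

Step 3
Reactants: 3 1-[(1S)-3-[tert-butyl(dimethyl)silyl]oxy-1-hydroxypropyl]cyclopropan-1-ol
Product: 5 (2R)-2-[2-[tert-butyl(dimethyl)silyl]oxyethyl]cyclobutan-1-one, via secondary mesylate 4 (not isolated)
Conditions: MsCl (1.1 equiv), Et3N (2.5 equiv), CH2Cl2, −20 °C to rt
Reagents that add atoms: none
Why: The secondary hydroxyl is sulfonylated to mesylate 4 and, as its C3–O bond ionises, the cyclopropane bond C6–C4 lying antiperiplanar to it migrates from C6 to C3 while the cyclopropanol oxygen becomes the C6 carbonyl, so the C3–C4 bond is formed and the four-membered ring closed in one event. The closest known reaction type is the semipinacol (pinacol-type) ring expansion of 1-(1-sulfonyloxyalkyl)cyclopropanols to 2-substituted cyclobutanones. The cyclobutanone ring C3–C4–C5–C6 closes by a suprafacial 1,2-alkyl shift, that is a three-to-four ring expansion and not an exo or endo attack on a π bond. The new stereocentre C3 is controlled by the stereospecific backside entry of C4 anti to the departing mesylate, so inversion converts the (1S)-carbinol into the (2R)-cyclobutanone. The step needs sulfonylation of the secondary hydroxyl and not of the tertiary cyclopropanol, which the easier access to the C3 hydroxyl and one equivalent of MsCl at low temperature should secure, and it needs concerted migration instead of free cation formation, elimination or oxirane closure by the hydroxyl (which after a second inversion would give the enantiomer), which the electron-rich strained cyclopropane σ bond and the push of the oxygen lone pair toward C=O should secure. Enolisation of the product is disfavoured by the extra strain of a cyclobutanone enolate, so the α-stereocentre should survive the amine base.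

Step 4
Reactants: 5 (2R)-2-[2-[tert-butyl(dimethyl)silyl]oxyethyl]cyclobutan-1-one
Product: 6 (5R)-5-[2-[tert-butyl(dimethyl)silyl]oxyethyl]oxolan-2-one
Conditions: mCPBA (1.3 equiv), CH2Cl2, 0 °C to rt
Reagents that add atoms: 3-chloroperoxybenzoic acid, OOC(=O)c1cccc(Cl)c1
Why: Baeyer–Villiger oxidation, in which the strained cyclobutanone adds the peracid readily and the more substituted α-carbon C3 of the Criegee adduct should migrate to oxygen with retention of configuration, which cuts the temporary C3–C6 bond and gives the (5R)-γ-lactone.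

Step 5
Reactants: 6 (5R)-5-[2-[tert-butyl(dimethyl)silyl]oxyethyl]oxolan-2-one; 7 (5-iodopent-1-yn-1-yl)trimethylsilane
Product: 9 (9R)-11-[tert-butyl(dimethyl)silyl]oxy-9-hydroxy-1-(trimethylsilyl)undec-1-yn-6-one, via alkyllithium 8 (not isolated)
Conditions: 7, t-BuLi (2.0 equiv), Et2O, −78 °C; then 6, THF, −78 °C; then H2O
Reagents that add atoms: none
Why: Iodine–lithium exchange followed by single nucleophilic acyl addition, in which the lithium lactolate formed from the γ-lactone and 8 should be stable at −78 °C so that the ketone (in equilibrium with its cyclic hemiketal) is released only on work-up and a second addition is avoided, the stereocentre not being involved.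

Step 6
Reactants: 9 (9R)-11-[tert-butyl(dimethyl)silyl]oxy-9-hydroxy-1-(trimethylsilyl)undec-1-yn-6-one
Product: 10 (3R)-1-[tert-butyl(dimethyl)silyl]oxy-6-methylidene-11-(trimethylsilyl)undec-10-yn-3-ol
Conditions: Ph3PCH3Br (3 equiv), NaN(SiMe3)2 (3 equiv), THF, 0 °C to rt
Reagents that add atoms: methyltriphenylphosphonium bromide, C[P+](c1ccccc1)(c1ccccc1)c1ccccc1.[Br-]
Why: Wittig methylenation, in which the open-chain γ-hydroxy ketone tautomer is intercepted by excess ylide (one equivalent is spent on the hydroxyl) to give the 1,1-disubstituted alkene that will deliver the peroxyketal carbon.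

Step 7
Reactants: 10 (3R)-1-[tert-butyl(dimethyl)silyl]oxy-6-methylidene-11-(trimethylsilyl)undec-10-yn-3-ol
Product: 11 (3R)-1-[tert-butyl(dimethyl)silyl]oxy-6-methylidene-11-(trimethylsilyl)undec-10-yn-3-yl methanesulfonate
Conditions: MsCl, Et3N, CH2Cl2, 0 °C
Reagents that add atoms: methanesulfonyl chloride, CS(=O)(=O)Cl
Why: Sulfonylation of the secondary alcohol through sulfene turns the C3 oxygen into a leaving group without breaking the C3–O bond, so the (R) configuration is kept.

Step 8
Reactants: 11 (3R)-1-[tert-butyl(dimethyl)silyl]oxy-6-methylidene-11-(trimethylsilyl)undec-10-yn-3-yl methanesulfonate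
Product: 12 (3R)-1-[tert-butyl(dimethyl)silyl]oxy-6-hydroperoxy-6-methoxy-11-(trimethylsilyl)undec-10-yn-3-yl methanesulfonate (both C6 epimers)
Conditions: O3, CH2Cl2/MeOH (4:1), −78 °C, Sudan Red 7B as end-point indicator; then N2 purge, no reductant
Reagents that add atoms: ozone, [O-][O+]=O; methanol, CO
Why: Ozonolysis with Criegee trapping, in which the electron-rich 1,1-disubstituted alkene should react far faster than the silylalkyne, the primary ozonide fragments to formaldehyde and the disubstituted carbonyl oxide at C6, and methanol adds to the latter to give the α-methoxy hydroperoxide.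

Step 9
Reactants: 12 (3R)-1-[tert-butyl(dimethyl)silyl]oxy-6-hydroperoxy-6-methoxy-11-(trimethylsilyl)undec-10-yn-3-yl methanesulfonate (both C6 epimers)
Product: 13 tert-butyl-[2-[(3S)-6-methoxy-6-[5-(trimethylsilyl)pent-4-yn-1-yl]-1,2-dioxan-3-yl]ethoxy]dimethylsilane (both C6 epimers)
Conditions: KOtBu (1.1 equiv), 18-crown-6 (1.1 equiv), THF, 0 °C
Reagents that add atoms: none
Why: Intramolecular alkylation of a hydroperoxide (Williamson-type, 6-exo-tet), in which the weakly basic α-effect hydroperoxide anion displaces the secondary mesylate by SN2 with inversion, setting the (3S) peroxide stereocentre and closing the 1,2-dioxane, while any early loss of the alkynyl silyl group is harmless because step 10 removes it.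

Step 10
Reactants: 13 tert-butyl-[2-[(3S)-6-methoxy-6-[5-(trimethylsilyl)pent-4-yn-1-yl]-1,2-dioxan-3-yl]ethoxy]dimethylsilane (both C6 epimers)
Product: 15 2-[(3S,6R)-6-methoxy-6-(pent-4-yn-1-yl)-1,2-dioxan-3-yl]ethan-1-ol, via silylalkyne alcohol 14 (not isolated)
Conditions: CSA (0.1 equiv), MeOH, rt; then K2CO3 (0.5 equiv), rt
Reagents that add atoms: methanol, CO
Why: Acid-catalysed ketal exchange followed by base-mediated protiodesilylation, in which reversible ionisation to the cyclic peroxycarbenium ion lets C6 settle under anomeric control with the methoxy group axial and both carbon substituents equatorial, which is the (3S,6R) isomer (any separated C6 epimer can be resubmitted), the same acid cleaves the primary TBS ether to give 14, and K2CO3 in MeOH then removes the alkynyl silyl group.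

Step 11
Reactants: 16 undec-1-yne
Product: 18 (E)-1-iodoundec-1-ene, via alkenylzirconocene 17 (not isolated)
Conditions: Cp2Zr(H)Cl (1.2 equiv), THF, rt; then I2, 0 °C
Reagents that add atoms: iodine, II
Why: Hydrozirconation–iodination, in which syn addition of Zr–H across the terminal alkyne places zirconium on the terminal carbon and iodinolysis of the C–Zr bond with retention gives the (E)-iodoalkene.

Step 12
Reactants: 15 2-[(3S,6R)-6-methoxy-6-(pent-4-yn-1-yl)-1,2-dioxan-3-yl]ethan-1-ol; 18 (E)-1-iodoundec-1-ene
Product: 19 2-[(3S,6R)-6-[(E)-hexadec-6-en-4-yn-1-yl]-6-methoxy-1,2-dioxan-3-yl]ethan-1-ol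
Conditions: Pd(PPh3)4 (5 mol%), CuI (10 mol%), i-Pr2NH, THF, rt
Reagents that add atoms: none
Why: Sonogashira coupling, in which oxidative addition of the zerovalent palladium complex into the alkenyl iodide, transmetalation from the copper acetylide and reductive elimination join the fragments with retention of the E geometry, dialkyl peroxyketals of this type being known to tolerate such mild room-temperature conditions.

Step 13
Reactants: 19 2-[(3S,6R)-6-[(E)-hexadec-6-en-4-yn-1-yl]-6-methoxy-1,2-dioxan-3-yl]ethan-1-ol
Product: 21 2-[(3S,6R)-6-[(E)-hexadec-6-en-4-yn-1-yl]-6-methoxy-1,2-dioxan-3-yl]acetic acid, via aldehyde 20 (not isolated)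
Conditions: TEMPO (0.2 equiv), PhI(OAc)2 (2.5 equiv), MeCN/H2O (1:1), rt
Reagents that add atoms: water, O
Why: Oxoammonium (TEMPO) oxidation, in which the primary alcohol is oxidised to aldehyde 20 and through its hydrate to the acid under non-basic conditions that should spare the peroxyketal and the enyne and avoid base-induced β-elimination of the peroxide, with no stereocentre touched.

**Compound list**

1 | (3S)-3-hydroxyoxolan-2-one | O[C@H]1CCOC1=O | starting material
2 | 1-[(1S)-1,3-dihydroxypropyl]cyclopropan-1-ol | OCC[C@H](O)C1(O)CC1 | intermediate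
3 | 1-[(1S)-3-[tert-butyl(dimethyl)silyl]oxy-1-hydroxypropyl]cyclopropan-1-ol | CC(C)(C)[Si](C)(C)OCC[C@H](O)C1(O)CC1 | intermediate
4 | (1S)-3-[tert-butyl(dimethyl)silyl]oxy-1-(1-hydroxycyclopropyl)propyl methanesulfonate | CC(C)(C)[Si](C)(C)OCC[C@H](OS(C)(=O)=O)C1(O)CC1 | intermediate
5 | (2R)-2-[2-[tert-butyl(dimethyl)silyl]oxyethyl]cyclobutan-1-one | CC(C)(C)[Si](C)(C)OCC[C@H]1CCC1=O | intermediate
6 | (5R)-5-[2-[tert-butyl(dimethyl)silyl]oxyethyl]oxolan-2-one | CC(C)(C)[Si](C)(C)OCC[C@H]1CCC(=O)O1 | intermediate
7 | (5-iodopent-1-yn-1-yl)trimethylsilane | C[Si](C)(C)C#CCCCI | starting material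
8 | [5-(trimethylsilyl)pent-4-yn-1-yl]lithium | [Li]CCCC#C[Si](C)(C)C | intermediate
9 | (9R)-11-[tert-butyl(dimethyl)silyl]oxy-9-hydroxy-1-(trimethylsilyl)undec-1-yn-6-one | CC(C)(C)[Si](C)(C)OCC[C@H](O)CCC(=O)CCCC#C[Si](C)(C)C | intermediate
10 | (3R)-1-[tert-butyl(dimethyl)silyl]oxy-6-methylidene-11-(trimethylsilyl)undec-10-yn-3-ol | CC(C)(C)[Si](C)(C)OCC[C@H](O)CCC(=C)CCCC#C[Si](C)(C)C | intermediate
11 | (3R)-1-[tert-butyl(dimethyl)silyl]oxy-6-methylidene-11-(trimethylsilyl)undec-10-yn-3-yl methanesulfonate | CC(C)(C)[Si](C)(C)OCC[C@H](OS(C)(=O)=O)CCC(=C)CCCC#C[Si](C)(C)C | intermediate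
12 | (3R)-1-[tert-butyl(dimethyl)silyl]oxy-6-hydroperoxy-6-methoxy-11-(trimethylsilyl)undec-10-yn-3-yl methanesulfonate (both C6 epimers) | CC(C)(C)[Si](C)(C)OCC[C@H](OS(C)(=O)=O)CCC(OC)(OO)CCCC#C[Si](C)(C)C | intermediate
13 | tert-butyl-[2-[(3S)-6-methoxy-6-[5-(trimethylsilyl)pent-4-yn-1-yl]-1,2-dioxan-3-yl]ethoxy]dimethylsilane (both C6 epimers) | CC(C)(C)[Si](C)(C)OCC[C@@H]1CCC(OC)(CCCC#C[Si](C)(C)C)OO1 | intermediate
14 | 2-[(3S,6R)-6-methoxy-6-[5-(trimethylsilyl)pent-4-yn-1-yl]-1,2-dioxan-3-yl]ethan-1-ol | C[Si](C)(C)C#CCCC[C@]1(OC)CC[C@@H](CCO)OO1 | intermediate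
15 | 2-[(3S,6R)-6-methoxy-6-(pent-4-yn-1-yl)-1,2-dioxan-3-yl]ethan-1-ol | C#CCCC[C@]1(OC)CC[C@@H](CCO)OO1 | intermediate
16 | undec-1-yne | CCCCCCCCCC#C | starting material
17 | chloridobis(cyclopentadienyl)[(E)-undec-1-en-1-yl]zirconium | CCCCCCCCC/C=C/[Zr](Cl)(C1C=CC=C1)C1C=CC=C1 | intermediate
18 | (E)-1-iodoundec-1-ene | CCCCCCCCC/C=C/I | intermediate
19 | 2-[(3S,6R)-6-[(E)-hexadec-6-en-4-yn-1-yl]-6-methoxy-1,2-dioxan-3-yl]ethan-1-ol | CCCCCCCCC/C=C/C#CCCC[C@]1(OC)CC[C@@H](CCO)OO1 | intermediate
20 | 2-[(3S,6R)-6-[(E)-hexadec-6-en-4-yn-1-yl]-6-methoxy-1,2-dioxan-3-yl]acetaldehyde | CCCCCCCCC/C=C/C#CCCC[C@]1(OC)CC[C@@H](CC=O)OO1 | intermediate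
21 | 2-[(3S,6R)-6-[(E)-hexadec-6-en-4-yn-1-yl]-6-methoxy-1,2-dioxan-3-yl]acetic acid | CCCCCCCCC/C=C/C#CCCC[C@]1(OC)CC[C@@H](CC(=O)O)OO1 | target

**Step count and risks**

Total steps: 13. Longest linear sequence: 12 (steps 1–10, 12 and 13; step 11 is the side branch).

Steps most likely to fail:

- **Step 9, peroxide ring closure.** Elimination across C3–C4 or C3–Cα may outrun substitution at the secondary centre, or the base may collapse the hydroperoxy ketal back to the ketone with loss of hydroperoxide. The fallback makes the C3–O–O bond first and the ketal second. It sets out from 11: the mesylate should be displaced intermolecularly, with inversion, by 2-methoxypropan-2-yl hydroperoxide (CsOH, DMF) to give the mixed peroxyketal tert-butyl-[(3S)-3-(2-methoxypropan-2-ylperoxy)-6-methylidene-11-(trimethylsilyl)undec-10-ynoxy]dimethylsilane F1. Ozonolysis of its methylidene group in CH2Cl2/MeOH with Me2S work-up should then give the ketone (9S)-11-[tert-butyl(dimethyl)silyl]oxy-9-(2-methoxypropan-2-ylperoxy)-1-(trimethylsilyl)undec-1-yn-6-one F2. CSA in MeOH should strip the 2-methoxypropan-2-yl group and the TBS ether, and the freed C3 hydroperoxide should add to the C6 ketone and be ketalised under the same anomeric control. The sequence comes back to the route at 14, which the carbonate stage of step 10 turns into 15.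

- **Step 1, Kulinkovich reaction on the free hydroxy lactone.** The α-alkoxide may tie up the titanium reagent by chelation so that cyclopropanation stalls, and the very polar triol may be lost to the aqueous phase on work-up. The fallback masks the hydroxyl first. It sets out from 1, which should be silylated (TESCl, imidazole) to (3S)-3-(triethylsilyloxy)oxolan-2-one F3. The same EtMgBr/Ti(OiPr)4 cyclopropanation should then give the less polar diol 1-[(1S)-3-hydroxy-1-(triethylsilyloxy)propyl]cyclopropan-1-ol F4. Its primary hydroxyl should be silylated (TBSCl, imidazole) to 1-[(1S)-3-[tert-butyl(dimethyl)silyl]oxy-1-(triethylsilyloxy)propyl]cyclopropan-1-ol F5. Selective cleavage of the secondary triethylsilyl ether (PPTS, MeOH, 0 °C) comes back to the route at 3.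

- **Step 5, single addition to the lactone.** A second addition of the alkyllithium after premature opening of the lactolate, or enolisation of the lactone, would erode the ketone. The fallback uses a chelated acyl donor. It sets out from 6, which should be opened with MeNH(OMe)·HCl and AlMe3 (CH2Cl2, 0 °C) to the hydroxy amide (4R)-6-[tert-butyl(dimethyl)silyl]oxy-4-hydroxy-N-methoxy-N-methylhexanamide F6. Treatment with two equivalents of 8 (the first is spent on the hydroxyl) should give a chelated tetrahedral adduct that cannot add again. Aqueous work-up comes back to the route at 9.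

Further compounds
F1 | step 9 | tert-butyl-[(3S)-3-(2-methoxypropan-2-ylperoxy)-6-methylidene-11-(trimethylsilyl)undec-10-ynoxy]dimethylsilane | CC(C)(C)[Si](C)(C)OCC[C@@H](OOC(C)(C)OC)CCC(=C)CCCC#C[Si](C)(C)C
F2 | step 9 | (9S)-11-[tert-butyl(dimethyl)silyl]oxy-9-(2-methoxypropan-2-ylperoxy)-1-(trimethylsilyl)undec-1-yn-6-one | CC(C)(C)[Si](C)(C)OCC[C@@H](OOC(C)(C)OC)CCC(=O)CCCC#C[Si](C)(C)C
F3 | step 1 | (3S)-3-(triethylsilyloxy)oxolan-2-one | CC[Si](CC)(CC)O[C@H]1CCOC1=O
F4 | step 1 | 1-[(1S)-3-hydroxy-1-(triethylsilyloxy)propyl]cyclopropan-1-ol | OCC[C@H](O[Si](CC)(CC)CC)C1(O)CC1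
F5 | step 1 | 1-[(1S)-3-[tert-butyl(dimethyl)silyl]oxy-1-(triethylsilyloxy)propyl]cyclopropan-1-ol | CC(C)(C)[Si](C)(C)OCC[C@H](O[Si](CC)(CC)CC)C1(O)CC1
F6 | step 5 | (4R)-6-[tert-butyl(dimethyl)silyl]oxy-4-hydroxy-N-methoxy-N-methylhexanamide | CC(C)(C)[Si](C)(C)OCC[C@H](O)CCC(=O)N(C)OC
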